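**Retrosynthetic overview**

1. The target is (+)-catechin carrying at C8 a two-unit ent-fisetinidol chain (A→B, 4α→6) and at C6 one ent-fisetinidol unit (D, 4α). The C4(D)–C6(catechin) bond is cut last, then C4(B)–C8(catechin); both are made by C4-carbocation (quinone-methide) Friedel–Crafts condensations of free phenolic flavan-3,4-diols.
2. The dimeric electrophile (A–B flavan-3,4-diol) comes from self-condensation of one monomer, ent-leucofisetinidin, which therefore supplies all three upper units.
3. ent-Leucofisetinidin comes from C4 carbonyl reduction of ent-fustin, itself obtained by debenzylation of its tribenzyl ether.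
4. Key ring formation: the pyran ring is closed once, by a chalcone-isomerase-type 6-endo oxa-Michael addition of a chalcone 2'-phenoxide, with flavanone-3-hydroxylase-type hydroxylation of the resulting enolate in the same flask (sets C2 and C3). The chalcone comes from an aldol condensation of an acetophenone with a benzaldehyde.
5. Ring order: the pyran ring of the monomer (step 2) is the only ring built; the benzene rings come with the starting materials and the catechin skeleton is bought intact.

Assumption: the SMILES is taken literally (three (2S,3R)-ent-fisetinidol units, each 4α-linked, i.e. 2,3-trans-3,4-cis, on (2R,3S)-catechin), and in step 2 the cinchonine-derived catalyst is taken to give the (2S,3S) series (otherwise its cinchonidine pseudo-enantiomer is used).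

**Route**

Step 1
Reactants: 1 1-[4-(benzyloxy)-2-hydroxyphenyl]ethan-1-one; 2 3,4-bis(benzyloxy)benzaldehyde
Product: 3 (E)-2'-hydroxy-4',3,4-tris(benzyloxy)chalcone
Conditions: KOH (3 equiv), EtOH, 25 °C, 24 h; then 2 M HCl
Reagents that add atoms: none
Why: Claisen–Schmidt condensation (crossed aldol, then E1cB dehydration) gives the thermodynamically favoured (E)-enone; no stereocentre is formed.

Step 2
Reactants: 3 (E)-2'-hydroxy-4',3,4-tris(benzyloxy)chalcone
Product: 5 (2S,3S)-7-(benzyloxy)-2-[3,4-bis(benzyloxy)phenyl]-3-hydroxy-2,3-dihydro-4H-chromen-4-one (tri-O-benzyl-ent-fustin), via flavanone enolate 4 (not isolated)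
Conditions: N-(9-anthracenylmethyl)cinchoninium chloride (10 mol %), cumene hydroperoxide (1.2 equiv), 50 % aq. KOH (20 mol %), toluene, −20 °C, 12 h; recrystallise (EtOAc–hexane)
Reagents that add atoms: cumene hydroperoxide, CC(C)(OO)c1ccccc1
Why: Proposed new method: the chiral ammonium ion pair of the 2'-phenoxide closes the pyran ring by a reversible chalcone-isomerase-type 6-endo oxa-Michael addition to enolate 4, which is hydroxylated irreversibly at C3 by the hydroperoxide anti to the 2-aryl group (2,3-trans), so C2 is fixed by dynamic kinetic selection inside the chiral ion pair and any 2,3-cis product epimerises at C3 to trans; the closest known reaction types are the Algar–Flynn–Oyamada oxidative cyclisation stopped at the dihydroflavonol stage, cinchona phase-transfer α-hydroxylation of enolates with cumene hydroperoxide, and cinchona-ammonium-catalysed oxa-Michael cyclisation of 2'-hydroxychalcones.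

Step 3
Reactants: 5 tri-O-benzyl-ent-fustin
Product: 6 (2S,3S)-2-(3,4-dihydroxyphenyl)-3,7-dihydroxy-2,3-dihydro-4H-chromen-4-one (ent-fustin)
Conditions: H2 (1 atm), Pd/C (10 wt % Pd), EtOAc–MeOH 1:1, 25 °C
Reagents that add atoms: none
Why: Heterogeneous hydrogenolysis cleaves the three aryl benzyl ethers, while the aryl ketone, the cyclic benzylic C2–O1 ether and both stereocentres are untouched under neutral conditions at 25 °C (no enolisation, no ring opening).

Step 4
Reactants: 6 ent-fustin
Product: 7 (2S,3R,4S)-2-(3,4-dihydroxyphenyl)-3,4-dihydro-2H-chromene-3,4,7-triol (ent-mollisacacidin)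
Conditions: NaBH4 (2 equiv), EtOH, 0 → 25 °C; then AcOH to pH 6
Reagents that add atoms: none
Why: Dihydroflavonol-4-reductase-type carbonyl reduction with NaBH4, in which hydride adds axially to C4 of the half-chair bearing equatorial 2-aryl and 3-OH groups (from the α face) and gives the equatorial 4β-alcohol, i.e. the 2,3-trans-3,4-trans (4S) diol, as is standard for trans-dihydroflavonols.

Step 5
Reactants: 7 ent-mollisacacidin (two molecules, one ionised and one as nucleophile)
Product: 9 ent-fisetinidol-(4α→6)-ent-leucofisetinidin (dimeric flavan-3,4-diol), via C4 carbocation 8 (not isolated)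
Conditions: 0.1 M HCl, H2O–1,4-dioxane 1:1, 25 °C, N2, stopped at ca. 35 % conversion; Sephadex LH-20 (EtOH), then preparative reversed-phase HPLC; unreacted 7 recycled
Reagents that add atoms: none
Why: Acid ionises the benzylic 4-OH to the 7-hydroxy-stabilised carbocation 8 (a protonated para-quinone methide), which is trapped in a Friedel–Crafts alkylation by C6 (ortho to 7-OH, para to O1) of a second molecule of 7, as in tannin chain growth; the new C4 centre of unit A forms under substrate control as both epimers, and the required 4α (3,4-cis, J3,4 about 6 Hz) epimer, from axial attack anti to axial H-3, is the minor one (about 1:2–3 against 4β) and is separated.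

Step 6
Reactants: 9 ent-fisetinidol-(4α→6)-ent-leucofisetinidin; 10 (+)-catechin (5 equiv)
Product: 12 ent-fisetinidol-(4α→6)-ent-fisetinidol-(4α→8)-catechin, via dimeric C4 carbocation 11 (not isolated)
Conditions: 9 added slowly to 10 in 0.1 M HCl, H2O–1,4-dioxane 1:1, 25 °C, N2; Sephadex LH-20, then preparative HPLC
Reagents that add atoms: none
Why: The phloroglucinol ring of catechin, present in excess, is far more nucleophilic than the resorcinol rings of 9 and captures cation 11 in a Friedel–Crafts alkylation mainly at the less hindered C8 (about 4:1 over C6); the new C4 centre of unit B again forms as both epimers under substrate control, and the 4α (3,4-cis) epimer is isolated.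

Step 7
Reactants: 12 ent-fisetinidol-(4α→6)-ent-fisetinidol-(4α→8)-catechin; 7 ent-mollisacacidin (1.5 equiv, slow addition)
Product: 13 ent-fisetinidol-(4α→6)-ent-fisetinidol-(4α→8)-catechin-(6→4α)-ent-fisetinidol (CNP0126838.1)
Conditions: 0.1 M HCl, H2O–1,4-dioxane 1:1, 25 °C, N2; Sephadex LH-20, then preparative HPLC
Reagents that add atoms: none
Why: Friedel–Crafts alkylation (SN1) under the acid conditions of step 5, where 7 ionises at its benzylic C4 as it does there: the last free phloroglucinol position (C6 of the catechin unit) remains much more nucleophilic than any resorcinol ring and is alkylated to give the angular tetraflavanoid; the new C4 centre of unit D forms as both epimers under substrate control, and the 4α (3,4-cis) epimer is isolated.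

**Compound list**

1 | 1-[4-(benzyloxy)-2-hydroxyphenyl]ethan-1-one | CC(=O)c1ccc(OCc2ccccc2)cc1O | starting material
2 | 3,4-bis(benzyloxy)benzaldehyde | O=Cc1ccc(OCc2ccccc2)c(OCc2ccccc2)c1 | starting material
3 | (E)-1-[4-(benzyloxy)-2-hydroxyphenyl]-3-[3,4-bis(benzyloxy)phenyl]prop-2-en-1-one | O=C(/C=C/c1ccc(OCc2ccccc2)c(OCc2ccccc2)c1)c1ccc(OCc2ccccc2)cc1O | intermediate
4 | (2R)-7-(benzyloxy)-2-[3,4-bis(benzyloxy)phenyl]-2H-chromen-4-olate (flavanone enolate, 2-aryl β; anion shown, counter-ion is the catalyst cation) | [O-]C1=C[C@H](c2ccc(OCc3ccccc3)c(OCc3ccccc3)c2)Oc2cc(OCc3ccccc3)ccc12 | intermediate (not isolated)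
5 | (2S,3S)-7-(benzyloxy)-2-[3,4-bis(benzyloxy)phenyl]-3-hydroxy-2,3-dihydro-4H-chromen-4-one (2,3-trans) | c1ccccc1COc1ccc2c(c1)O[C@@H](c1ccc(OCc3ccccc3)c(OCc3ccccc3)c1)[C@H](O)C2=O | intermediate
6 | (2S,3S)-2-(3,4-dihydroxyphenyl)-3,7-dihydroxy-2,3-dihydro-4H-chromen-4-one (ent-fustin) | Oc1ccc2c(c1)O[C@@H](c1ccc(O)c(O)c1)[C@H](O)C2=O | intermediate
7 | (2S,3R,4S)-2-(3,4-dihydroxyphenyl)-3,4-dihydro-2H-chromene-3,4,7-triol (ent-mollisacacidin; 2,3-trans-3,4-trans) | Oc1ccc2c(c1)O[C@@H](c1ccc(O)c(O)c1)[C@H](O)[C@H]2O | intermediate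
8 | (2S,3R)-2-(3,4-dihydroxyphenyl)-3,7-dihydroxy-3,4-dihydro-2H-chromen-4-ylium (C4 carbocation of 7) | Oc1ccc2c(c1)O[C@@H](c1ccc(O)c(O)c1)[C@H](O)[CH+]2 | intermediate (not isolated)
9 | ent-fisetinidol-(4α→6)-ent-leucofisetinidin: (2S,3R,4S)-3,4-diol unit B bearing at C6 the (2S,3R,4R)-2-(3,4-dihydroxyphenyl)-3,7-dihydroxychroman-4-yl unit A (2,3-trans-3,4-cis) | Oc1ccc2c(c1)O[C@@H](c1ccc(O)c(O)c1)[C@H](O)[C@@H]2c1cc2c(cc1O)O[C@@H](c1ccc(O)c(O)c1)[C@H](O)[C@H]2O | intermediate
10 | (+)-catechin, (2R,3S)-2-(3,4-dihydroxyphenyl)chromane-3,5,7-triol | Oc1cc(O)c2c(c1)O[C@H](c1ccc(O)c(O)c1)[C@@H](O)C2 | starting material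
11 | C4 carbocation of unit B of 9 | Oc1ccc2c(c1)O[C@@H](c1ccc(O)c(O)c1)[C@H](O)[C@@H]2c1cc2c(cc1O)O[C@@H](c1ccc(O)c(O)c1)[C@H](O)[CH+]2 | intermediate (not isolated)
12 | ent-fisetinidol-(4α→6)-ent-fisetinidol-(4α→8)-catechin: unit A (2S,3R,4R) on C6 of unit B (2S,3R,4S), both 2,3-trans-3,4-cis, unit B on C8 of (2R,3S)-catechin | Oc1ccc2c(c1)O[C@@H](c1ccc(O)c(O)c1)[C@H](O)[C@@H]2c1cc2c(cc1O)O[C@@H](c1ccc(O)c(O)c1)[C@H](O)[C@@H]2c1c(O)cc(O)c2c1O[C@H](c1ccc(O)c(O)c1)[C@@H](O)C2 | intermediate
13 | ent-fisetinidol-(4α→6)-ent-fisetinidol-(4α→8)-catechin-(6→4α)-ent-fisetinidol: as 12, with unit D (2S,3R,4S; 2,3-trans-3,4-cis) on C6 of the catechin unit | Oc1ccc2c(c1)O[C@@H](c1ccc(O)c(O)c1)[C@H](O)[C@@H]2c1cc2c(cc1O)O[C@@H](c1ccc(O)c(O)c1)[C@H](O)[C@@H]2c1c(O)c([C@@H]2c3ccc(O)cc3O[C@@H](c3ccc(O)c(O)c3)[C@@H]2O)c(O)c2c1O[C@H](c1ccc(O)c(O)c1)[C@@H](O)C2 | target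

**Step count and risks**

Total steps: 7. Longest linear sequence: 7 steps (1 and 2 → 3 → 5 → 6 → 7 → 9 → 12 → 13).

Steps 5, 6 and 7 each deliver the required 4α (3,4-cis) epimer as the minor product of substrate control, so each depends on chromatographic separation from the 4β epimer.

Most likely to fail, first: step 2. The enantioselectivity of the tandem ring closure/hydroxylation is untested, and over-oxidation to the flavonol or 5-exo closure to an aurone-type product can compete. The fallback closes the same O1–C2 bond through an epoxide. It sets out from 3, whose 2'-OH is protected (MOMCl, i-Pr2NEt, CH2Cl2) to give (E)-1-[4-(benzyloxy)-2-(methoxymethoxy)phenyl]-3-[3,4-bis(benzyloxy)phenyl]prop-2-en-1-one F1. Juliá–Colonna epoxidation of this enone (poly-D-leucine, urea–H2O2, DBU, THF) gives the (αS,βR)-epoxide [(2S,3R)-3-[3,4-bis(benzyloxy)phenyl]oxiran-2-yl][4-(benzyloxy)-2-(methoxymethoxy)phenyl]methanone F2. HCl in MeOH–THF at 55 °C then removes the acetal, and the freed phenol opens the epoxide 6-endo at the benzylic carbon with inversion, giving the 2,3-trans (2S,3S) product and coming back to the route at 5.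

Second: step 5. The self-condensation is statistical (both molecules carry an ionisable 4-OH), gives some (4→8) isomers and higher oligomers, and the weak resorcinol-type nucleophile gives the smallest 4α share of the three couplings.

Third: step 6. The bulky dimeric cation 11 may react sluggishly or be captured by 9 itself, and C6 attack and the 4β epimer reduce the yield. The fallback builds the trimer linearly with a blocking group and does not need 9. It sets out from 7 and 10, which are condensed (0.1 M HCl, excess 10) to ent-fisetinidol-(4α→8)-catechin F3. Monobromination of the remaining phloroglucinol position (N-bromosuccinimide, THF, −40 °C) gives ent-fisetinidol-(4α→8)-6-bromocatechin F4. Condensation of F4 with 7 (0.1 M HCl) can now occur only at C6 of the upper unit and gives ent-fisetinidol-(4α→6)-ent-fisetinidol-(4α→8)-6-bromocatechin F5. Hydrogenolytic debromination (H2, Pd/C, Et3N, MeOH) comes back to the route at 12.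

**Further compounds**

F1 | step 2 | (E)-1-[4-(benzyloxy)-2-(methoxymethoxy)phenyl]-3-[3,4-bis(benzyloxy)phenyl]prop-2-en-1-one | O=C(/C=C/c1ccc(OCc2ccccc2)c(OCc2ccccc2)c1)c1ccc(OCc2ccccc2)cc1OCOC
F2 | step 2 | [(2S,3R)-3-[3,4-bis(benzyloxy)phenyl]oxiran-2-yl][4-(benzyloxy)-2-(methoxymethoxy)phenyl]methanone | O=C([C@H]1O[C@@H]1c1ccc(OCc2ccccc2)c(OCc2ccccc2)c1)c1ccc(OCc2ccccc2)cc1OCOC
F3 | step 6 | ent-fisetinidol-(4α→8)-catechin (upper unit 2S,3R,4S; catechin 2R,3S) | Oc1ccc2c(c1)O[C@@H](c1ccc(O)c(O)c1)[C@H](O)[C@@H]2c1c(O)cc(O)c2c1O[C@H](c1ccc(O)c(O)c1)[C@@H](O)C2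
F4 | step 6 | ent-fisetinidol-(4α→8)-6-bromocatechin | Oc1ccc2c(c1)O[C@@H](c1ccc(O)c(O)c1)[C@H](O)[C@@H]2c1c(O)c(Br)c(O)c2c1O[C@H](c1ccc(O)c(O)c1)[C@@H](O)C2
F5 | step 6 | ent-fisetinidol-(4α→6)-ent-fisetinidol-(4α→8)-6-bromocatechin | Oc1ccc2c(c1)O[C@@H](c1ccc(O)c(O)c1)[C@H](O)[C@@H]2c1cc2c(cc1O)O[C@@H](c1ccc(O)c(O)c1)[C@H](O)[C@@H]2c1c(O)c(Br)c(O)c2c1O[C@H](c1ccc(O)c(O)c1)[C@@H](O)C2
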